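## Structural features

Eupaheliangolide A is a germacrane-type lactone: a ten-membered carbocycle (C1–C10) trans-fused across C6–C7 to an α-methylene-γ-butyrolactone (O–C6, C7–C11, C11=C13, C12=O). The carbocycle carries a cross-conjugated dienone, with E C1=C2 and Z C4=C5 (methyl on C4) on either side of the C3 ketone, and a tertiary allylic alcohol at C10. Three contiguous stereocentres, C6, C7 and C8 (all R), bear the lactone oxygen, the lactone carbon C11 and the tigloyloxy group. The fourth, C10 (R), is quaternary and separated from the triad by the C9 methylene, so it cannot be relayed from it. The exocyclic enoate and the dienone are Michael acceptors, the lactone and tiglate are base-labile, and the medium ring invites transannular and sigmatropic side reactions, so strong nucleophiles, strong acid and prolonged heating must be avoided late. The real difficulty is twofold: building the O6/C11/O8 array on C6–C7–C8 with the two oxygens differentiated, and closing a ten-membered ring that contains a Z-trisubstituted enone. The key step exploits that on C7 the carbon C11 is anti to the C8 oxygen while O6 is the lactone oxygen, which is the pattern left when a trans C7–C8 epoxide is opened at C7, with inversion, by a carbon tethered to O6.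

## Logic of the disconnections

26 ⇒ 25. The O–H at C10 is traced back to an O–Si bond. The tertiary allylic hydroxyl would interfere with hydride, organozinc, NaH and chromium steps, so it stays masked from step 3 to step 13. The forward step must be a fluoride cleavage that spares lactone, tiglate and dienone.

25 ⇒ 24 ⇒ 23. The C3 ketone is taken back to the carbinol, then the ring bond C3–C4 is cut. This bond lies between a carbonyl carbon and an sp2 carbon whose Z geometry can be stored in an alkenyl iodide, and both termini are already present in 19. The gain is the change from a ten-membered ring to an open chain. The forward step must add an alkenyl metal to an aldehyde in the presence of three ester-type carbonyls, at high dilution; the C3 configuration is irrelevant.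

23 ⇒ 22. The C3 aldehyde is traced back to a dimethyl acetal. Carrying C3 at the aldehyde level removes a deprotection and an oxidation. The hydrolysis must be mild enough for the tertiary silyl ether.

22 ⇒ 19 + 20. The acyl C–O bond at O8 is cut. The C8 hydroxyl is the only free hydroxyl in 19, so no selectivity question arises. The forward step must acylate a hindered secondary alcohol without conjugate addition to the exocyclic enoate.

19 ⇒ 16. The bonds C7–C11 and C11=C13 are cut and the C8 oxygen is reconnected to C7 as an epoxide. This removes the lactone ring, the methylene and the C7 stereocentre in one move, and O6 and O8 are differentiated automatically (one carries the tether, the other is the epoxide oxygen). The forward step must attack C7 and not C8, through carbon and not oxygen, with inversion, and must not transfer phosphorus to O8.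

16 ⇒ 14 + 15. The ester C–O bond at O6 is cut. The forward step must be neutral so that the epoxide and acetal survive.

14 ⇒ 13. The two C–O bonds of the oxirane are cut to give E C7=C8. The C6 hydroxyl directs a reagent-controlled epoxidation, which removes two stereocentres. The forward step must be matched with the C6 configuration and must choose C7=C8 over the other allylic alkene C4=C5.

13 ⇒ 6 + 10. The C6–C7 bond is cut into an E-alkenyl metal and an aldehyde of comparable size. The E geometry comes from syn hydrometallation and C6 from a chiral ligand. The forward step must transfer an alkenyl group enantioselectively to a sensitive β-iodoenal.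

10 ⇒ 9 ⇒ 7. The aldehyde is taken back to the alcohol, then C–I and C–H are removed from across the alkyne. The forward step must add hydride and iodine trans, with iodine on C4.

6 ⇒ 5 ⇒ 3 + 4. The O–Si bond is cut, then C9–C10. A propargyl anion equivalent adds to a methyl ketone, and the forward step must distinguish the methyl and alkenyl flanks to set C10.

3 ⇒ 1 + 2. The C1=C2 bond is cut into a stabilised ylide and an aldehyde; the forward step must give the E enone.

## Other disconnections considered

Alternative 1: The cut is the C2–C3 bond, with an auxiliary C5–C10 bond added, so the precursor of A1 is a cyclohexanol with a vinyl group on the carbinol carbon C10 and an isopropenyl group on C5. The forward key step would be the anionic oxy-Cope rearrangement of its potassium alkoxide (KH, 18-crown-6) and silylation of the enolate to A1.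
- In favour: the ring expansion needs no high dilution and is among the most dependable entries to cyclodeca-1,5-dienes, and C6–C8 would be set on a six-membered ring. On certainty of the key event and on ring formation it is the better plan.
- Against: A1 has no oxygen at C3, no C1=C2, no C10 methyl (C10 is at the ketone level, so the tertiary alcohol needs a methyl addition to a mobile cyclodecenone with no clear facial bias), no C13 and no lactone. Z C4=C5 requires a boat-like transition state where the chair normally gives E. The 1,5-diene can also undergo Cope rearrangement back to a divinylcyclohexane on heating.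
- Comparison: structurally it closes the ring early but leaves at least five functional-group tasks, whereas the chosen plan installs all four stereocentres and both enone alkenes before ring closure. Mechanistically the pericyclic step stands on firmer ground than the polar tandem chosen here. In step economy it is estimated to need well over twenty steps against fourteen.

Alternative 2: The cuts are C4–C5 and C8–C9, made together, and the two extra cyclobutane bonds (C4–C9, C5–C8) must be broken afterwards. The forward key step would be irradiation of the two photo-partners near 350 nm to give A2, followed by thermal opening of the bicyclo[2.2.0]hexane.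
- In favour: two C–C bonds form in one operation, C10 is set early on a cyclohexenone, and no macrocyclisation is needed. On bond-forming economy of the key step it is the better plan.
- Against: regiochemistry and facial selectivity of the cycloaddition are open, and the cyclobutene partner is a strained, fully functionalised silyl enol ether with two stereocentres. The fragmentation must break C4–C9 and C5–C8 in preference to cycloreversion or C6–C7 cleavage, and must give Z C4=C5. The C4=C5/C8=C9 diene it releases is a 1,5-diene open to Cope rearrangement at the temperature needed. C8 emerges at the ketone level and needs a stereoselective reduction next to C7, C1–C2 is saturated, and the lactone and C13 are still missing.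
- Comparison: structurally it is fast to the carbon ring but poor in oxidation-state fit. Mechanistically its selectivity rests on excited-state and diradical steps that are harder to steer than the stereospecific epoxide opening. In step economy the redox repairs would outweigh the early gain.

Alternative 3: The cuts are C2–C3 and C3–C4, with carbon monoxide supplying C3. The open-chain precursor of A3 has iodine on C4 and tin on C2, and the forward key step (Pd(PPh3)4, CO, high dilution) would give A3, the same compound as 25.
- In favour: the ketone oxidation level is reached directly, so one operation replaces three of the chosen route (steps 11–13). On step economy of the ring closure it is the better plan, and on stereochemistry it is the equal, since neither closure sets a stereocentre that survives.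
- Against: an E-alkenylstannane on C2 must be carried beside the alkenyl iodide or installed late. Direct coupling to a nine-membered diene competes with CO insertion. The alkenylpalladium on C4 sits close to the exocyclic enoate and could insert it before CO. It also leaves the C6–C8 triad unsolved, so a lactone construction like the chosen one would still be needed, and the chain would lack the C3 carbon on which the chosen precursor is defined.
- Comparison: both closures use the same C4–I bond. The chromium route avoids CO, tin and palladium near the enoate, at the cost of two redox-neutral adjustments.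

Key step: step 9

Remarks and assumptions:
- Atom labels C1–C13 are those of the target; stereodescriptors in names follow each compound's own numbering.
- Structure check: the epoxy ester 16 is 6R,7S,8R,10R in target numbering. The free epoxy alcohol 14 is 6R,7R,8R only because the CIP ranking at C7 changes on acylation. The lactone 19 is 6S,7R,8R,10R, which becomes the 6R,7R,8R,10R array of the target once iodine is replaced by C3. C7 is inverted and C6, C8 are retained, so no configuration needs correcting.
- Design change at the spectator terminus: C3 is carried as a dimethyl acetal (aldehyde level) and not as a primary silyl ether. A primary tert-butyldimethylsilyl ether cannot be removed with confidence beside the tertiary triethylsilyl ether at C10 and would need a separate oxidation. Carbon skeleton and disconnection are unchanged.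
- Assumption: the bisphosphine antipode in step 2 is the one that gives 4R-5, and (−)-MIB in step 6 directs alkenyl transfer to the Si face of 10 as with other aldehydes. Both assignments are to be confirmed (Mosher ester of 13) before scale-up.

## Steps

Step 1
Reactants: 1 2,2-dimethoxyacetaldehyde; 2 1-(triphenyl-λ5-phosphanylidene)propan-2-one
Product: 3 (3E)-5,5-dimethoxypent-3-en-2-one
Conditions: CH2Cl2 (1 as its commercial aqueous solution), rt
Reagents that add atoms: none
Why: Wittig olefination with a carbonyl-stabilised ylide should give the E enone, and the acetal is inert to the neutral medium.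

Step 2
Reactants: 3 (3E)-5,5-dimethoxypent-3-en-2-one; 4 allenylboronic acid pinacol ester
Product: 5 (2E,4R)-1,1-dimethoxy-4-methylhept-2-en-6-yn-4-ol
Conditions: CuOAc (5 mol%), Ph-BPE (6 mol%, antipode as assumed), LiOtBu (10 mol%), i-PrOH (1.0 equiv), THF, −60 °C
Reagents that add atoms: none
Why: Copper-alkoxide-catalysed asymmetric propargylation of a ketone with an allenylboronate (boron-to-copper exchange, then SE2′ addition through a six-membered transition state) should give the homopropargylic 1,2-adduct and not the conjugate adduct; the bisphosphine distinguishes the alkenyl and methyl flanks of the carbonyl and sets C10 as R.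

Step 3
Reactants: 5 (2E,4R)-1,1-dimethoxy-4-methylhept-2-en-6-yn-4-ol
Product: 6 (2E,4R)-1,1-dimethoxy-4-methyl-4-[(triethylsilyl)oxy]hept-2-en-6-yne
Conditions: Et3SiCl, imidazole, DMAP (cat.), DMF, 40 °C
Reagents that add atoms: chlorotriethylsilane, CC[Si](Cl)(CC)CC
Why: Silylation of a tertiary alcohol under imidazole/DMAP catalysis; a silyl triflate is avoided because it would activate the dimethyl acetal.

Step 4
Reactants: 7 but-2-yn-1-ol
Product: 9 (2Z)-3-iodobut-2-en-1-ol, via cyclic alkenylalanate 8 (not isolated)
Conditions: NaAlH2(OCH2CH2OCH3)2, THF, 0 °C; then I2, −78 °C → rt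
Reagents that add atoms: iodine, [I][I]
Why: Alkoxide-directed trans-hydroalumination of a propargylic alcohol places aluminium on C3 in the five-membered alanate 8, and iodinolysis with retention should give the Z iodide that stores the C4=C5 geometry of the target.

Step 5
Reactants: 9 (2Z)-3-iodobut-2-en-1-ol
Product: 10 (2Z)-3-iodobut-2-enal
Conditions: MnO2, CH2Cl2, rt, dark; filtered and used at once
Reagents that add atoms: none
Why: Allylic alcohol oxidation on MnO2 is neutral and should leave the Z geometry and the C–I bond untouched.

Step 6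
Reactants: 6 (2E,4R)-1,1-dimethoxy-4-methyl-4-[(triethylsilyl)oxy]hept-2-en-6-yne; 10 (2Z)-3-iodobut-2-enal
Product: 13 (2Z,4S,5E,8R,9E)-2-iodo-11,11-dimethoxy-8-methyl-8-[(triethylsilyl)oxy]undeca-2,5,9-trien-4-ol, via alkenyldicyclohexylborane 11 (not isolated), via alkenylmethylzinc 12 (not isolated)
Conditions: Cy2BH (from BH3·SMe2, cyclohexene), toluene, 0 °C → rt; Me2Zn, −78 °C; (−)-MIB (5 mol%); then 10, −30 → 0 °C
Reagents that add atoms: none
Why: Syn hydroboration of the terminal alkyne, boron-to-zinc exchange and amino-alcohol-catalysed 1,2-addition of the alkenylzinc to the aldehyde (Oppolzer-type alkenylation) should give the E allylic alcohol; (−)-MIB directs the alkenyl group to the Si face and sets C6 (4S in 13), and any C6 epimer is removed in step 7.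

Step 7
Reactants: 13 (2Z,4S,5E,8R,9E)-2-iodo-11,11-dimethoxy-8-methyl-8-[(triethylsilyl)oxy]undeca-2,5,9-trien-4-ol
Product: 14 (1R,2Z)-1-[(2R,3R)-3-{(2R,3E)-5,5-dimethoxy-2-methyl-2-[(triethylsilyl)oxy]pent-3-en-1-yl}oxiran-2-yl]-3-iodobut-2-en-1-ol
Conditions: Ti(OiPr)4 (20 mol%), D-(−)-diisopropyl tartrate (24 mol%), t-BuOOH (2 equiv, anhydrous), 4 Å MS, CH2Cl2, −20 °C
Reagents that add atoms: tert-butyl hydroperoxide, CC(C)(C)OO
Why: Sharpless asymmetric epoxidation of a secondary E allylic alcohol: D-(−)-tartrate is matched with this carbinol for C7=C8 (erythro, that is anti, epoxy alcohol) and mismatched for the Z iodoalkene, which is also electron-poor and cis-substituted, so oxygen should reach one face of C7=C8 only and set C7 and C8; the C6 epimer of 13 reacts far more slowly and is left behind.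

Step 8
Reactants: 14 (1R,2Z)-1-[(2R,3R)-3-{(2R,3E)-5,5-dimethoxy-2-methyl-2-[(triethylsilyl)oxy]pent-3-en-1-yl}oxiran-2-yl]-3-iodobut-2-en-1-ol; 15 (diethoxyphosphoryl)acetic acid
Product: 16 (1R,2Z)-1-[(2S,3R)-3-{(2R,3E)-5,5-dimethoxy-2-methyl-2-[(triethylsilyl)oxy]pent-3-en-1-yl}oxiran-2-yl]-3-iodobut-2-en-1-yl (diethoxyphosphoryl)acetate
Conditions: DCC, DMAP (cat.), CH2Cl2, 0 °C → rt
Reagents that add atoms: none
Why: Steglich esterification is neutral and should leave the epoxide, the acetal and the silyl ether intact; the change of the oxirane C2 descriptor from R in 14 to S in 16 is a matter of CIP ranking only.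

Step 9
Reactants: 16 (1R,2Z)-1-[(2S,3R)-3-{(2R,3E)-5,5-dimethoxy-2-methyl-2-[(triethylsilyl)oxy]pent-3-en-1-yl}oxiran-2-yl]-3-iodobut-2-en-1-yl (diethoxyphosphoryl)acetate
Product: 19 (4R,5S)-4-{(1R,3R,4E)-1-hydroxy-6,6-dimethoxy-3-methyl-3-[(triethylsilyl)oxy]hex-4-en-1-yl}-5-[(1Z)-2-iodoprop-1-en-1-yl]-3-methylideneoxolan-2-one, via sodium phosphonate carbanion 17 (not isolated), via phosphonolactone sodium enolate 18 (not isolated)
Conditions: NaH (1.05 equiv), THF, −20 → 0 °C; then CH2O (monomer in THF, from cracked paraformaldehyde), −20 → 0 °C; aq. NH4Cl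
Reagents that add atoms: formaldehyde, C=O
Why: Proposed new method: deprotonation gives the phosphonate-stabilised carbanion 17, whose carbon C11 attacks C7 of the epoxide from the side opposite the C7–O bond, so the C7–C11 bond and the γ-lactone form together while the oxygen stays on C8; the C8 alkoxide then takes the acidic C11 proton through a six-membered transfer to give the stabilised enolate 18, which undergoes Horner–Wadsworth–Emmons olefination with formaldehyde and expels sodium diethyl phosphate. The closest known reaction types are the intermolecular opening of epoxides by phosphonoacetate carbanions, the one-flask intramolecular Michael addition/methylenation of phosphonoacetates of γ-hydroxy enones, and the formaldehyde olefination of α-phosphono-γ-lactones; what is new is an epoxide as the internal electrophile in the same flask. The lactone closes in the 5-exo-tet mode, which the three-atom O6–C12–C11 tether allows at C7 only, since attack at C8 would be 6-endo. C7 is the only new stereocentre and is set by inversion at the epoxide carbon, so it follows from the Sharpless epoxidation; C6 and C8 are untouched, and the anti relation of O6 and the epoxide oxygen lets the tether reach the rear of C7 in a staggered conformation, which gives the trans lactone. The step needs C-alkylation at C7 in preference to O-alkylation and to phosphoryl migration: the soft carbanion and the five-membered transition state favour carbon attack at C7, and the fast proton transfer that turns the C8 alkoxide into a hydroxyl removes the nucleophile needed to carry phosphorus to O8, to take the silyl group from O10 or to translactonise, provided no excess base is used and the mixture stays at or below 0 °C.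

Step 10
Reactants: 19 (4R,5S)-4-{(1R,3R,4E)-1-hydroxy-6,6-dimethoxy-3-methyl-3-[(triethylsilyl)oxy]hex-4-en-1-yl}-5-[(1Z)-2-iodoprop-1-en-1-yl]-3-methylideneoxolan-2-one; 20 tiglic acid
Product: 22 (1R,3R,4E)-1-{(2S,3R)-2-[(1Z)-2-iodoprop-1-en-1-yl]-4-methylidene-5-oxooxolan-3-yl}-6,6-dimethoxy-3-methyl-3-[(triethylsilyl)oxy]hex-4-en-1-yl (2E)-2-methylbut-2-enoate, via tiglic trichlorobenzoic anhydride 21 (not isolated)
Conditions: 20, 2,4,6-Cl3C6H2COCl, Et3N, THF, rt; then 19, DMAP (cat.), toluene, rt → 40 °C
Reagents that add atoms: none
Why: Yamaguchi esterification through the mixed anhydride 21; the C8 hydroxyl is the only free hydroxyl, and the E (tiglate) geometry is the stable one, so no isomerisation to the angelate is expected.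

Step 11
Reactants: 22 (1R,3R,4E)-1-{(2S,3R)-2-[(1Z)-2-iodoprop-1-en-1-yl]-4-methylidene-5-oxooxolan-3-yl}-6,6-dimethoxy-3-methyl-3-[(triethylsilyl)oxy]hex-4-en-1-yl (2E)-2-methylbut-2-enoate
Product: 23 (1R,3R,4E)-1-{(2S,3R)-2-[(1Z)-2-iodoprop-1-en-1-yl]-4-methylidene-5-oxooxolan-3-yl}-3-methyl-6-oxo-3-[(triethylsilyl)oxy]hex-4-en-1-yl (2E)-2-methylbut-2-enoate
Conditions: PPTS (10 mol%), acetone/H2O (20:1), rt
Reagents that add atoms: water, O
Why: Acid-catalysed hydrolysis of an α,β-unsaturated dimethyl acetal runs through an allyl-stabilised oxocarbenium ion and is fast under conditions that should spare the tertiary triethylsilyl ether, the esters and the alkenyl iodide; the E geometry is retained.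

Step 12
Reactants: 23 (1R,3R,4E)-1-{(2S,3R)-2-[(1Z)-2-iodoprop-1-en-1-yl]-4-methylidene-5-oxooxolan-3-yl}-3-methyl-6-oxo-3-[(triethylsilyl)oxy]hex-4-en-1-yl (2E)-2-methylbut-2-enoate
Product: 24 (3aR,4R,6R,7E,10Z,11aR)-9-hydroxy-6,10-dimethyl-3-methylidene-2-oxo-6-[(triethylsilyl)oxy]-2,3,3a,4,5,6,9,11a-octahydrocyclodeca[b]furan-4-yl (2E)-2-methylbut-2-enoate (both epimers at C9, which is C3 of the target)
Conditions: CrCl2 (8 equiv), NiCl2 (0.1 equiv), degassed DMSO, rt, 0.003 M, slow addition of 23
Reagents that add atoms: none
Why: Nozaki–Hiyama–Kishi reaction: zerovalent nickel inserts into the C4–I bond with retention, transmetallation gives an alkenyl species of trivalent chromium that adds 1,2 to the aldehyde and to no ester; high dilution favours closure of the ten-membered ring, and the configuration of the new carbinol is irrelevant because it is oxidised next.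

Step 13
Reactants: 24 (3aR,4R,6R,7E,10Z,11aR)-9-hydroxy-6,10-dimethyl-3-methylidene-2-oxo-6-[(triethylsilyl)oxy]-2,3,3a,4,5,6,9,11a-octahydrocyclodeca[b]furan-4-yl (2E)-2-methylbut-2-enoate
Product: 25 (3aR,4R,6R,7E,10Z,11aR)-6,10-dimethyl-3-methylidene-2,9-dioxo-6-[(triethylsilyl)oxy]-2,3,3a,4,5,6,9,11a-octahydrocyclodeca[b]furan-4-yl (2E)-2-methylbut-2-enoate
Conditions: Dess–Martin periodinane, NaHCO3, CH2Cl2, 0 °C → rt
Reagents that add atoms: none
Why: Dess–Martin oxidation of the doubly allylic alcohol, buffered with NaHCO3, should give the cross-conjugated dienone without migration of either double bond; both C3 epimers converge.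

Step 14
Reactants: 25 (3aR,4R,6R,7E,10Z,11aR)-6,10-dimethyl-3-methylidene-2,9-dioxo-6-[(triethylsilyl)oxy]-2,3,3a,4,5,6,9,11a-octahydrocyclodeca[b]furan-4-yl (2E)-2-methylbut-2-enoate
Product: 26 eupaheliangolide A, (3aR,4R,6R,7E,10Z,11aR)-6-hydroxy-6,10-dimethyl-3-methylidene-2,9-dioxo-2,3,3a,4,5,6,9,11a-octahydrocyclodeca[b]furan-4-yl (2E)-2-methylbut-2-enoate
Conditions: HF·pyridine, pyridine, THF, 0 °C → rt
Reagents that add atoms: none
Why: Fluoride-mediated cleavage of the tertiary Si–O bond under buffered, weakly acidic conditions should leave the lactone, the tiglate and the dienone untouched and free the C10 hydroxyl of the target.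

## Compound list

1 | 2,2-dimethoxyacetaldehyde | COC(OC)C=O | starting material
2 | 1-(triphenyl-λ5-phosphanylidene)propan-2-one | CC(=O)C=P(c1ccccc1)(c1ccccc1)c1ccccc1 | starting material
3 | (3E)-5,5-dimethoxypent-3-en-2-one | CC(=O)/C=C/C(OC)OC | intermediate
4 | allenylboronic acid pinacol ester | C=C=CB1OC(C)(C)C(C)(C)O1 | starting material
5 | (2E,4R)-1,1-dimethoxy-4-methylhept-2-en-6-yn-4-ol | C#CC[C@@](C)(O)/C=C/C(OC)OC | intermediate
6 | (2E,4R)-1,1-dimethoxy-4-methyl-4-[(triethylsilyl)oxy]hept-2-en-6-yne | C#CC[C@@](C)(O[Si](CC)(CC)CC)/C=C/C(OC)OC | intermediate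
7 | but-2-yn-1-ol | CC#CCO | starting material
8 | sodium 2,2-bis(2-methoxyethoxy)-3-methyl-2,5-dihydro-1,2-oxaaluminol-2-uide (cyclic alkenylalanate) | [Na+].CC1=CCO[Al-]1(OCCOC)OCCOC | intermediate (not isolated)
9 | (2Z)-3-iodobut-2-en-1-ol | C/C(I)=C/CO | intermediate
10 | (2Z)-3-iodobut-2-enal | C/C(I)=C/C=O | intermediate
11 | dicyclohexyl{(1E,4R,5E)-7,7-dimethoxy-4-methyl-4-[(triethylsilyl)oxy]hepta-1,5-dien-1-yl}borane | C1CCCCC1B(C1CCCCC1)/C=C/C[C@@](C)(O[Si](CC)(CC)CC)/C=C/C(OC)OC | intermediate (not isolated)
12 | {(1E,4R,5E)-7,7-dimethoxy-4-methyl-4-[(triethylsilyl)oxy]hepta-1,5-dien-1-yl}(methyl)zinc | C[Zn]/C=C/C[C@@](C)(O[Si](CC)(CC)CC)/C=C/C(OC)OC | intermediate (not isolated)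
13 | (2Z,4S,5E,8R,9E)-2-iodo-11,11-dimethoxy-8-methyl-8-[(triethylsilyl)oxy]undeca-2,5,9-trien-4-ol | C/C(I)=C/[C@@H](O)/C=C/C[C@@](C)(O[Si](CC)(CC)CC)/C=C/C(OC)OC | intermediate
14 | (1R,2Z)-1-[(2R,3R)-3-{(2R,3E)-5,5-dimethoxy-2-methyl-2-[(triethylsilyl)oxy]pent-3-en-1-yl}oxiran-2-yl]-3-iodobut-2-en-1-ol | C/C(I)=C/[C@@H](O)[C@H]1O[C@@H]1C[C@@](C)(O[Si](CC)(CC)CC)/C=C/C(OC)OC | intermediate
15 | (diethoxyphosphoryl)acetic acid | O=C(O)CP(=O)(OCC)OCC | starting material
16 | (1R,2Z)-1-[(2S,3R)-3-{(2R,3E)-5,5-dimethoxy-2-methyl-2-[(triethylsilyl)oxy]pent-3-en-1-yl}oxiran-2-yl]-3-iodobut-2-en-1-yl (diethoxyphosphoryl)acetate | C/C(I)=C/[C@@H](OC(=O)CP(=O)(OCC)OCC)[C@H]1O[C@@H]1C[C@@](C)(O[Si](CC)(CC)CC)/C=C/C(OC)OC | intermediate (key-step precursor)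
17 | sodium salt of 16 deprotonated at the phosphonoacetate carbon C11 | [Na+].CCOP(=O)(OCC)[CH-]C(=O)O[C@H](/C=C(/C)I)[C@H]1O[C@@H]1C[C@@](C)(O[Si](CC)(CC)CC)/C=C/C(OC)OC | intermediate (not isolated)
18 | sodium enolate of the 3-(diethoxyphosphoryl) lactone: (4R,5S)-4-{(1R,3R,4E)-1-hydroxy-6,6-dimethoxy-3-methyl-3-[(triethylsilyl)oxy]hex-4-en-1-yl}-5-[(1Z)-2-iodoprop-1-en-1-yl]-2-oxooxolan-3-ide bearing P(O)(OEt)2 on C3 | [Na+].CCOP(=O)(OCC)[C-]1C(=O)O[C@H](/C=C(/C)I)[C@H]1[C@H](O)C[C@@](C)(O[Si](CC)(CC)CC)/C=C/C(OC)OC | intermediate (not isolated)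
19 | (4R,5S)-4-{(1R,3R,4E)-1-hydroxy-6,6-dimethoxy-3-methyl-3-[(triethylsilyl)oxy]hex-4-en-1-yl}-5-[(1Z)-2-iodoprop-1-en-1-yl]-3-methylideneoxolan-2-one | C=C1C(=O)O[C@H](/C=C(/C)I)[C@H]1[C@H](O)C[C@@](C)(O[Si](CC)(CC)CC)/C=C/C(OC)OC | intermediate (key-step product)
20 | tiglic acid, (2E)-2-methylbut-2-enoic acid | C/C=C(\C)C(=O)O | starting material
21 | (2E)-2-methylbut-2-enoic 2,4,6-trichlorobenzoic anhydride | C/C=C(\C)C(=O)OC(=O)c1c(Cl)cc(Cl)cc1Cl | intermediate (not isolated)
22 | (1R,3R,4E)-1-{(2S,3R)-2-[(1Z)-2-iodoprop-1-en-1-yl]-4-methylidene-5-oxooxolan-3-yl}-6,6-dimethoxy-3-methyl-3-[(triethylsilyl)oxy]hex-4-en-1-yl (2E)-2-methylbut-2-enoate | C=C1C(=O)O[C@H](/C=C(/C)I)[C@H]1[C@H](OC(=O)/C(C)=C/C)C[C@@](C)(O[Si](CC)(CC)CC)/C=C/C(OC)OC | intermediate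
23 | (1R,3R,4E)-1-{(2S,3R)-2-[(1Z)-2-iodoprop-1-en-1-yl]-4-methylidene-5-oxooxolan-3-yl}-3-methyl-6-oxo-3-[(triethylsilyl)oxy]hex-4-en-1-yl (2E)-2-methylbut-2-enoate | C=C1C(=O)O[C@H](/C=C(/C)I)[C@H]1[C@H](OC(=O)/C(C)=C/C)C[C@@](C)(O[Si](CC)(CC)CC)/C=C/C=O | intermediate
24 | (3aR,4R,6R,7E,10Z,11aR)-9-hydroxy-6,10-dimethyl-3-methylidene-2-oxo-6-[(triethylsilyl)oxy]-2,3,3a,4,5,6,9,11a-octahydrocyclodeca[b]furan-4-yl (2E)-2-methylbut-2-enoate, both C9 epimers | C=C1C(=O)O[C@@H]2/C=C(/C)C(O)/C=C/[C@](C)(O[Si](CC)(CC)CC)C[C@@H](OC(=O)/C(C)=C/C)[C@@H]12 | intermediate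
25 | (3aR,4R,6R,7E,10Z,11aR)-6,10-dimethyl-3-methylidene-2,9-dioxo-6-[(triethylsilyl)oxy]-2,3,3a,4,5,6,9,11a-octahydrocyclodeca[b]furan-4-yl (2E)-2-methylbut-2-enoate | C=C1C(=O)O[C@@H]2/C=C(/C)C(=O)/C=C/[C@](C)(O[Si](CC)(CC)CC)C[C@@H](OC(=O)/C(C)=C/C)[C@@H]12 | intermediate
26 | eupaheliangolide A, (3aR,4R,6R,7E,10Z,11aR)-6-hydroxy-6,10-dimethyl-3-methylidene-2,9-dioxo-2,3,3a,4,5,6,9,11a-octahydrocyclodeca[b]furan-4-yl (2E)-2-methylbut-2-enoate | C=C1C(=O)O[C@@H]2/C=C(/C)C(=O)/C=C/[C@](C)(O)C[C@@H](OC(=O)/C(C)=C/C)[C@@H]12 | target

## Step count and least certain steps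

Total: 14 steps. Longest linear sequence: 12 steps (steps 1, 2, 3, 6, 7, 8, 9, 10, 11, 12, 13, 14); steps 4 and 5 form the short branch to 10.

**Step 9 (key step).** The most likely failure is that the stabilised carbanion opens the 1,2-disubstituted epoxide too slowly at or below 0 °C. On warming, the small equilibrium amount of C8 alkoxide can take the phosphoryl group from C11 (which leads on to a cyclopropane), the enolate oxygen can alkylate in place of carbon, or the triethylsilyl group can move from O10 to O8.

The fallback is phosphorus-free, so heating is allowed, and uses known reaction types. It sets out from 14 and comes back at 19.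
- Esterification of 14 with 2,2,2-trichloroethyl hydrogen malonate F1 (from Meldrum's acid and 2,2,2-trichloroethanol; DCC, DMAP) would give the epoxy malonate F2.
- Soft enolisation (DBU, LiCl, MeCN, rt to 50 °C) should bring about the 5-exo C-alkylation of the malonate by the epoxide and give the α-(trichloroethoxycarbonyl) lactone F3.
- Reductive removal of the trichloroethyl group (Zn, THF/aqueous KH2PO4) would give the α-carboxy lactone F4.
- Decarboxylative Mannich methylenation (Et2NH, aqueous CH2O) would then deliver 19.

**Step 12.** The most likely failure is slow closure of the ten-membered ring, so that intermolecular coupling and protonolysis of the alkenylchromium species win; capture of the alkenylnickel intermediate by the neighbouring exocyclic enoate is a second possibility.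

The fallback closes the same bond at the ketone level by reductive elimination from an acyl(alkenyl)palladium ring. It sets out from 23 and comes back at 25, which also bypasses step 13.
- Iodine–tin exchange (Pd(PPh3)4, Me3SnSnMe3, toluene) would give the alkenylstannane aldehyde F5.
- Pinnick oxidation (NaClO2, NaH2PO4, 2-methylbut-2-ene) would give the alkenylstannane acid F6.
- 1-Chloro-N,N,2-trimethylprop-1-en-1-amine would convert it under neutral conditions into the acid chloride F7, used without isolation.
- Intramolecular acyl Stille coupling (Pd2(dba)3, tri(2-furyl)phosphine, toluene, high dilution) would give 25.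

**Step 2.** The most likely failure is poor facial discrimination between the methyl and alkenyl flanks of the ketone, or partial allenyl in place of propargyl transfer.

The fallback replaces asymmetric catalysis by resolution. It sets out from 3 and comes back at 5. Barbier propargylation (Zn, propargyl bromide, THF) would give the racemic tertiary alcohol F8, and preparative chromatography on a chiral stationary phase would supply 5.

**Step 6.** The most likely failure is erosion of enantioselectivity by uncatalysed background addition promoted by the boron and zinc Lewis acids, together with Z-to-E isomerisation of 10 during the slow addition.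

The fallback changes the nucleophile. It sets out from 6 and 10 and comes back at 13. Zinc–ProPhenol alkynylation (Me2Zn, ProPhenol antipode giving 4R, Ph3P=O, toluene, 0 °C) would give the propargylic alcohol F9. Hydroxyl-directed trans-reduction (NaAlH2(OCH2CH2OCH3)2, THF, 0 °C) would give 13, with step 7 again removing any C6 epimer.

## Further compounds

F1 | step 9 | 2,2,2-trichloroethyl hydrogen malonate, 3-oxo-3-(2,2,2-trichloroethoxy)propanoic acid | OC(=O)CC(=O)OCC(Cl)(Cl)Cl
F2 | step 9 | (1R,2Z)-1-[(2S,3R)-3-{(2R,3E)-5,5-dimethoxy-2-methyl-2-[(triethylsilyl)oxy]pent-3-en-1-yl}oxiran-2-yl]-3-iodobut-2-en-1-yl 2,2,2-trichloroethyl propanedioate | C/C(I)=C/[C@@H](OC(=O)CC(=O)OCC(Cl)(Cl)Cl)[C@H]1O[C@@H]1C[C@@](C)(O[Si](CC)(CC)CC)/C=C/C(OC)OC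
F3 | step 9 | 2,2,2-trichloroethyl (4R,5S)-4-{(1R,3R,4E)-1-hydroxy-6,6-dimethoxy-3-methyl-3-[(triethylsilyl)oxy]hex-4-en-1-yl}-5-[(1Z)-2-iodoprop-1-en-1-yl]-2-oxooxolane-3-carboxylate (C3 epimers) | ClC(Cl)(Cl)COC(=O)C1C(=O)O[C@H](/C=C(/C)I)[C@H]1[C@H](O)C[C@@](C)(O[Si](CC)(CC)CC)/C=C/C(OC)OC
F4 | step 9 | (4R,5S)-4-{(1R,3R,4E)-1-hydroxy-6,6-dimethoxy-3-methyl-3-[(triethylsilyl)oxy]hex-4-en-1-yl}-5-[(1Z)-2-iodoprop-1-en-1-yl]-2-oxooxolane-3-carboxylic acid (C3 epimers) | OC(=O)C1C(=O)O[C@H](/C=C(/C)I)[C@H]1[C@H](O)C[C@@](C)(O[Si](CC)(CC)CC)/C=C/C(OC)OC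
F5 | step 12 | (1R,3R,4E)-3-methyl-1-{(2S,3R)-4-methylidene-5-oxo-2-[(1Z)-2-(trimethylstannyl)prop-1-en-1-yl]oxolan-3-yl}-6-oxo-3-[(triethylsilyl)oxy]hex-4-en-1-yl (2E)-2-methylbut-2-enoate | C=C1C(=O)O[C@H](/C=C(/C)[Sn](C)(C)C)[C@H]1[C@H](OC(=O)/C(C)=C/C)C[C@@](C)(O[Si](CC)(CC)CC)/C=C/C=O
F6 | step 12 | (2E,4R,6R)-4-methyl-6-{[(2E)-2-methylbut-2-enoyl]oxy}-6-{(2S,3R)-4-methylidene-5-oxo-2-[(1Z)-2-(trimethylstannyl)prop-1-en-1-yl]oxolan-3-yl}-4-[(triethylsilyl)oxy]hex-2-enoic acid | C=C1C(=O)O[C@H](/C=C(/C)[Sn](C)(C)C)[C@H]1[C@H](OC(=O)/C(C)=C/C)C[C@@](C)(O[Si](CC)(CC)CC)/C=C/C(=O)O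
F7 | step 12 | acid chloride of F6, (1R,3R,4E)-6-chloro-3-methyl-1-{(2S,3R)-4-methylidene-5-oxo-2-[(1Z)-2-(trimethylstannyl)prop-1-en-1-yl]oxolan-3-yl}-6-oxo-3-[(triethylsilyl)oxy]hex-4-en-1-yl (2E)-2-methylbut-2-enoate | C=C1C(=O)O[C@H](/C=C(/C)[Sn](C)(C)C)[C@H]1[C@H](OC(=O)/C(C)=C/C)C[C@@](C)(O[Si](CC)(CC)CC)/C=C/C(=O)Cl
F8 | step 2 | racemic (2E)-1,1-dimethoxy-4-methylhept-2-en-6-yn-4-ol | C#CCC(C)(O)/C=C/C(OC)OC
F9 | step 6 | (2Z,4R,8R,9E)-2-iodo-11,11-dimethoxy-8-methyl-8-[(triethylsilyl)oxy]undeca-2,9-dien-5-yn-4-ol | C/C(I)=C/[C@@H](O)C#CC[C@@](C)(O[Si](CC)(CC)CC)/C=C/C(OC)OC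
A1 | alternative 1 | cyclodeca-1,5-diene from the oxy-Cope step: C10 trimethylsilyl enol ether, Z C4=C5, tert-butyldimethylsilyl ethers on C6 and C8, 2-(4-methoxybenzyloxy)ethyl on C7 | C[Si](C)(C)O/C1=C\CC/C(C)=C\[C@@H](O[Si](C)(C)C(C)(C)C)[C@H](CCOCc2ccc(OC)cc2)[C@H](O[Si](C)(C)C(C)(C)C)C1
A2 | alternative 2 | cis-anti-cis tricyclic photoadduct, a cyclohexanone fused to a bicyclo[2.2.0]hexane carrying two silyl ethers and a methoxycarbonylmethyl group | O=C1CC[C@](C)(O)[C@H]2[C@]1(C)[C@@H]3[C@@H](O[Si](C)(C)C(C)(C)C)[C@H](CC(=O)OC)[C@]23O[Si](C)(C)C(C)(C)C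
A3 | alternative 3 | C10 triethylsilyl ether of eupaheliangolide A, identical with 25 | C=C1C(=O)O[C@@H]2/C=C(/C)C(=O)/C=C/[C@](C)(O[Si](CC)(CC)CC)C[C@@H](OC(=O)/C(C)=C/C)[C@@H]12
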